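**Retrosynthetic overview**
1. The target is a 3-aroyl-1H-isochromene. Both benzene rings are bought, so the pyran ring is the only ring to build, and it is closed in the last step.
2. C3–C(=O) and C(=O)–aryl: carbonylative Suzuki–Miyaura coupling (CO plus 2,4-dimethoxyphenylboronic acid) of 3-bromo-6,7-dimethoxy-1H-isochromene.
3. O2–C3 (ring closure, new): Cu-catalysed intramolecular O-vinylation of 2-(2,2-dibromovinyl)-4,5-dimethoxybenzyl alcohol, run in the same flask as line 2.
4. C3=C4: dibromomethylenation of the lactol/hydroxy aldehyde obtained by half-reduction of 5,6-dimethoxyphthalide. The lactone ring is opened again and only delivers C1 and C4 at different oxidation levels.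

Assumption: the SMILES holds no stereocentre and its only non-aromatic C=C is locked in the ring, so the target is achiral and "single enantiomer" needs no stereocontrol; 1, 3, 6 and 7 are taken as catalogue chemicals.

Step 1
Reactants: 1 5,6-dimethoxy-2-benzofuran-1(3H)-one (5,6-dimethoxyphthalide)
Product: 2 5,6-dimethoxy-1,3-dihydro-2-benzofuran-1-ol (lactol, racemic and configurationally labile hemiacetal carbon)
Conditions: DIBAL-H (1.15 equiv, toluene), CH2Cl2, −78 °C, 1.5 h; MeOH quench, aq. Rochelle salt; used crude
Reagents that add atoms: none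
Why: Partial lactone reduction, in which the aluminium hemiacetal from one hydride transfer survives at −78 °C until the quench so reduction stops at the lactol; the aryl methyl ethers are inert and the racemic hemiacetal centre disappears in step 2.

Step 2
Reactants: 2 5,6-dimethoxy-1,3-dihydro-2-benzofuran-1-ol; 3 (dibromomethyl)triphenylphosphonium bromide
Product: 5 [2-(2,2-dibromoethenyl)-4,5-dimethoxyphenyl]methanol, via 2-(hydroxymethyl)-4,5-dimethoxybenzaldehyde 4 (not isolated)
Conditions: 3 (2.0 equiv), KOt-Bu (1.9 equiv), THF, 0 °C to rt, 20 min; then 2, rt, 1 h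
Reagents that add atoms: (dibromomethyl)triphenylphosphonium bromide (3), BrC(Br)[P+](c1ccccc1)(c1ccccc1)c1ccccc1.[Br-]
Why: Wittig-type dibromomethylenation (first stage of the Corey–Fuchs/Ramirez olefination), in which the lactol equilibrates with open aldehyde 4 and 4 is drained by pre-formed Ph3P=CBr2; no CBr4/Ph3PBr2 is present, so the free benzylic OH is not brominated, the slight deficit of base avoids loss of HBr, and no stereocentre is formed.

Step 3
Reactants: 5 [2-(2,2-dibromoethenyl)-4,5-dimethoxyphenyl]methanol; 6 (2,4-dimethoxyphenyl)boronic acid; 7 carbon monoxide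
Product: 9 (6,7-dimethoxy-1H-isochromen-3-yl)(2,4-dimethoxyphenyl)methanone, via 3-bromo-6,7-dimethoxy-1H-isochromene 8 (not isolated)
Conditions: (a) CuI (10 mol %), 1,10-phenanthroline (20 mol %), Cs2CO3 (1.5 equiv), toluene (0.05 M), 80 °C, Ar; (b) same flask: 6 (1.5 equiv), PdCl2(dppf) (5 mol %), Cs2CO3 (2 equiv), CO (7, 3 bar), 80 °C
Reagents that add atoms: (2,4-dimethoxyphenyl)boronic acid (6), COc1ccc(B(O)O)c(OC)c1; carbon monoxide (7), [C-]#[O+]
Why: Proposed new method: one-pot Cu-catalysed 6-endo O-vinylation / Pd-catalysed carbonylative Suzuki–Miyaura coupling of a gem-dibromovinyl benzylic alcohol, in which the phenanthroline–Cu(I) alkoxide of 5 can reach only the C–Br bond cis to the arene, so oxidative addition and C–O reductive elimination with retention close the six-membered enol ether and leave the trans bromide as α-bromo enol ether 8 (which can no longer lose HBr); Pd(0) then inserts into this activated C–Br bond, CO insertion into the electron-rich α-alkoxyvinyl–Pd bond outruns transmetalation of the ortho-substituted boronic acid, and the acyl–Pd species couples with 6 to give the ketone without forming a stereocentre; the closest known reaction types are the Cu-catalysed cyclisation of 2-(gem-dibromovinyl)phenols to 2-bromobenzofurans, the Cu-catalysed intramolecular O-vinylation of aliphatic alcohols with simple vinyl bromides, and the Pd-catalysed domino C–N coupling/carbonylation/Suzuki coupling of 2-(gem-dibromovinyl)anilines to 2-aroylindoles, none of which, to my knowledge, has been shown for an aliphatic alcohol on a gem-dibromoalkene or for a non-aromatic 1H-isochromene ring.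

**Compound list**
1 | 5,6-dimethoxy-2-benzofuran-1(3H)-one (5,6-dimethoxyphthalide) | COc1cc2COC(=O)c2cc1OC | starting material
2 | 5,6-dimethoxy-1,3-dihydro-2-benzofuran-1-ol (racemic lactol) | COc1cc2COC(O)c2cc1OC | intermediate
3 | (dibromomethyl)triphenylphosphonium bromide | BrC(Br)[P+](c1ccccc1)(c1ccccc1)c1ccccc1.[Br-] | starting material
4 | 2-(hydroxymethyl)-4,5-dimethoxybenzaldehyde (open-chain tautomer of 2) | COc1cc(CO)c(C=O)cc1OC | intermediate
5 | [2-(2,2-dibromoethenyl)-4,5-dimethoxyphenyl]methanol | COc1cc(CO)c(C=C(Br)Br)cc1OC | intermediate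
6 | (2,4-dimethoxyphenyl)boronic acid | COc1ccc(B(O)O)c(OC)c1 | starting material
7 | carbon monoxide | [C-]#[O+] | starting material
8 | 3-bromo-6,7-dimethoxy-1H-isochromene | COc1cc2COC(Br)=Cc2cc1OC | intermediate
9 | (6,7-dimethoxy-1H-isochromen-3-yl)(2,4-dimethoxyphenyl)methanone (CNP0233831.0, achiral) | COc1ccc(C(=O)C2=Cc3cc(OC)c(OC)cc3CO2)c(OC)c1 | target

Total step count: 3. Longest linear sequence: 3 steps (1 → 2 → 5 → 9).

**Three steps most likely to fail**

Step 3 (the proposed new step).
- Risks: Cs2CO3 may strip HBr from 5 to give the bromoalkyne, which would close 5-exo to a (bromomethylene)phthalan. The Cu alkoxide may couple too slowly. Direct Suzuki coupling without CO may compete.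
- Fallback, known chemistry only, sets out from 1 and comes back at 9. LiAlH4 in THF reduces 1 to (4,5-dimethoxybenzene-1,2-diyl)dimethanol F1. This symmetric diol is mono-alkylated (NaH, 1 equiv, then 2-chloro-N-methoxy-N-methylacetamide, THF) to 2-{[2-(hydroxymethyl)-4,5-dimethoxyphenyl]methoxy}-N-methoxy-N-methylacetamide F2. Commercial 2,4-dimethoxyphenylmagnesium bromide (2.2 equiv, THF, 0 °C) then gives, by Weinreb ketone synthesis, 1-(2,4-dimethoxyphenyl)-2-{[2-(hydroxymethyl)-4,5-dimethoxyphenyl]methoxy}ethan-1-one F3. MnO2 in CH2Cl2 oxidises only the benzylic alcohol to 2-{[2-(2,4-dimethoxyphenyl)-2-oxoethoxy]methyl}-4,5-dimethoxybenzaldehyde F4. Catalytic piperidinium acetate in hot toluene closes the ring by intramolecular aldol addition to (2,4-dimethoxyphenyl)(4-hydroxy-6,7-dimethoxy-3,4-dihydro-1H-isochromen-3-yl)methanone F5, which loses water in the flask and gives 9.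

Step 2.
- Risks: the free OH or lactol may quench part of the ylide. Any surplus base can trigger a Cannizzaro/Tishchenko return to 1 or loss of HBr from 5.
- Fallback, a protecting-group route, sets out from 2 and comes back at 5. TBSCl and imidazole in DMF trap the open form as 2-({[tert-butyl(dimethyl)silyl]oxy}methyl)-4,5-dimethoxybenzaldehyde F6. The classical CBr4/PPh3 olefination in CH2Cl2 at 0 °C, now safe because no OH is left, gives tert-butyl{[2-(2,2-dibromoethenyl)-4,5-dimethoxyphenyl]methoxy}dimethylsilane F7. TBAF in THF then releases 5.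

Step 1.
- Risks: over-reduction to the diol, or acid-induced loss of water from 2 to the reactive 5,6-dimethoxyisobenzofuran during work-up.
- Fallback sets out from 1 and comes back at 2 through its open form 4. The lactone is opened with MeNH(OMe)·HCl/AlMe3 in CH2Cl2 to 2-(hydroxymethyl)-N,4,5-trimethoxy-N-methylbenzamide F8, which is used at once. LiAlH4 (THF, −78 to 0 °C) gives a chelated tetrahedral intermediate that cannot be reduced further, and this collapses on neutral work-up to 4 and hence 2.

**Further compounds**
F1 | step 3 | (4,5-dimethoxybenzene-1,2-diyl)dimethanol | COc1cc(CO)c(CO)cc1OC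
F2 | step 3 | 2-{[2-(hydroxymethyl)-4,5-dimethoxyphenyl]methoxy}-N-methoxy-N-methylacetamide | COc1cc(CO)c(COCC(=O)N(C)OC)cc1OC
F3 | step 3 | 1-(2,4-dimethoxyphenyl)-2-{[2-(hydroxymethyl)-4,5-dimethoxyphenyl]methoxy}ethan-1-one | COc1ccc(C(=O)COCc2cc(OC)c(OC)cc2CO)c(OC)c1
F4 | step 3 | 2-{[2-(2,4-dimethoxyphenyl)-2-oxoethoxy]methyl}-4,5-dimethoxybenzaldehyde | COc1ccc(C(=O)COCc2cc(OC)c(OC)cc2C=O)c(OC)c1
F5 | step 3 | (2,4-dimethoxyphenyl)(4-hydroxy-6,7-dimethoxy-3,4-dihydro-1H-isochromen-3-yl)methanone (racemic diastereomer mixture, not isolated) | COc1ccc(C(=O)C2OCc3cc(OC)c(OC)cc3C2O)c(OC)c1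
F6 | step 2 | 2-({[tert-butyl(dimethyl)silyl]oxy}methyl)-4,5-dimethoxybenzaldehyde | COc1cc(C=O)c(CO[Si](C)(C)C(C)(C)C)cc1OC
F7 | step 2 | tert-butyl{[2-(2,2-dibromoethenyl)-4,5-dimethoxyphenyl]methoxy}dimethylsilane | COc1cc(C=C(Br)Br)c(CO[Si](C)(C)C(C)(C)C)cc1OC
F8 | step 1 | 2-(hydroxymethyl)-N,4,5-trimethoxy-N-methylbenzamide | COc1cc(CO)c(cc1OC)C(=O)N(C)OC
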